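The meeting on the flask opened with what stays the same between two runs: the first member held that target, divided by a pool, follows one curve in time in alpha and in eta, which differ in their charge of free base.

| setting | alpha | eta | flask |
|---|---|---|---|
| acidic substrate | 0.35 M | 0.35 M | 0.35 M |
| free base | 0.245 M | 0.12 M | 0.245 M |
| electrophile | 0.70 M | 0.70 M | 0.700 M |
| temperature | 90 °C | 90 °C | 90 °C |
| remark | the very flask that is asked about, followed so far | run made earlier |  |
| time |  |  | 2.0 d |

| run | time / h | target / % |
|---|---|---|
| alpha | 8.00 | 51.5 |
| alpha | 15.0 | 42.1 |
| alpha | 20.0 | 36.0 |
| alpha | 30.0 | 29.0 |
| eta | 2.00 | 31.2 |
| eta | 6.00 | 27.6 |
| eta | 12.0 | 21.8 |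
| eta | 20.0 | 18.0 |

(readings scatter by 0.5 percentage points)

- east: at 2.0 d add free base, 100% of the amount charged, then wait 4.0 d
- south-west: at 2.0 d raise the temperature by 25 K, then wait 4.0 d
- south-east: at 2.0 d take out 90% of the target then present, then wait 4.0 d
- north: at 2.0 d add free base, 100% of the amount charged, then wait 4.0 d
- west: change nothing and wait 4.0 d more

- what is taken out of target is counted as made
- the numbers in the tables scatter with a standard deviation of 0.5 percentage points
- additions bring no volume worth counting
- the earlier runs do not show what temperature does; that part of a forecast is a guess

- target, in percent of the acidic substrate first charged, at 2.0 d
- the remedy with the largest gain of target, or "none" below 2 percentage points (east / south-west / south-east / north / west / none)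
- target present, with what was taken out counted in, in percent of the acidic substrate first charged, after east
- target present, with what was taken out counted in, in percent of the acidic substrate first charged, after south-west

She defined the pool, the percentage of the acidic substrate charged that the smallest charge can carry into target and whatever target becomes, as that smallest charge over the charge of acidic substrate, counting one of each per target. This gives 70.0% for alpha, with free base as limiting reagent, and 34.3% for eta. At 20.0 h the two runs stand at 0.514 and 0.525 of their pools, which she took as one curve.

The second member then compared rates at two moments in alpha. Between the first two readings target fell by 0.0134 /h of the charge, and between the last two by 0.00700 /h, which is slower. He read from this a decay of the rate itself of 0.0483 /h.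

Carrying that on from the last reading, my own reckoning puts target at 22.4% at 2.0 d. Adding free base in east lifts the pool to 100%, and holding target at the same share of the pool gives me 32.0%.

The forecast entered 21.5% (range 19.5% to 24%), 26% after east, which is below mine, 18% after south-west, and south-east as best remedy, reading the loss as a “reversible conversion to a by-product”.

The flask gives 24.2% at 2.0 d, 31.3% after east and 50.0% after south-west, and the best remedy is south-west, gaining 26 percentage points.

    acidic substrate + free base ⇌ protonated base + anion, settled at all times (K = 1.80, ΔH = −34.0 kJ/mol)
    electrophile + anion → target (k = 4.00 /M/h, Ea = 70.0 kJ/mol)
    target ⇌ isomer of the product (K = 2.20, k = 0.0440 /h, Ea = 118 kJ/mol, ΔH = −80.0 kJ/mol)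
    (constants at 90 °C)

Anion passes into target with a half-life of 0.25 h at the charged concentrations, far shorter than the 16 h of the forward passing of target into isomer of the product. The relaxation of target and isomer of the product by this step alone, both ways together, has a half-life of 10.8 h, short against 2.0 d, and at that time the flask holds 24.2% target and 45.8% isomer of the product, together 70.0% against a pool of 70.0%. A second flask, charged like this one but with 0.17 M of electrophile, has a pool of 48.6% and holds, at 48.0 h, target and isomer of the product together at 48.6%.

The numbers in the tables were generated by integration with made-up constants; noise was put on by code.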